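**Retrosynthetic overview**

1. No ring is formed in the route: rings A, B and C and the C2 stereocentre are bought intact as (2S)-naringenin 1, and only ring A is decorated.
2. C6–prenyl bond: disconnected to an O5-prenyl ether made from prenol 2. The ether first steers iodination to C8 and is then relayed from O5 to C6 by a clay-promoted [1,3] shift.
3. C8–C1'' bond (key disconnection): light-driven nickel cross-electrophile coupling of the ring A C8 iodide with an epoxy alcohol made in one step from methyl (S)-glycidate 3, which supplies the side-chain stereocentre.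
4. Only the 7- and 4'-hydroxyls are masked (silyl ethers, removed last); the 5-OH is masked only transiently as the prenyl ether and the side-chain hydroxyls are never protected.
5. Order: silylation → O5-prenylation → C8 iodination → O-to-C prenyl shift → C8–C coupling → desilylation, with the epoxide arm made in parallel.

Assumption: (2S)-naringenin 1 and methyl (2S)-oxirane-2-carboxylate 3 are bought as single enantiomers (ee checked on receipt). TBS = tert-butyldimethylsilyl.

**Route**

Step 1
Reactants: 1 (2S)-naringenin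
Product: 4 (2S)-7-(TBSO)-2-[4-(TBSO)phenyl]-5-hydroxychroman-4-one
Conditions: TBSCl (2.3 equiv), imidazole (5 equiv), DMF, 0 °C → rt
Reagents that add atoms: tert-butyldimethylsilyl chloride, CC(C)(C)[Si](C)(C)Cl
Why: Phenol silylation in which the 7- and 4'-OH react while the 5-OH, locked in a hydrogen bond to the C4 carbonyl, stays free, and the weak base does not open ring C, so C2 remains (S).

Step 2
Reactants: 4 (2S)-7-(TBSO)-2-[4-(TBSO)phenyl]-5-hydroxychroman-4-one; 2 prenol (3-methylbut-2-en-1-ol)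
Product: 5 (2S)-7-(TBSO)-2-[4-(TBSO)phenyl]-5-(3-methylbut-2-enyloxy)chroman-4-one
Conditions: PPh3 (1.5 equiv), DIAD (1.5 equiv), THF, 0 °C → rt
Reagents that add atoms: none
Why: Mitsunobu etherification in which the chelated 5-OH (the only acidic OH left) displaces the activated primary allylic oxygen of prenol under essentially neutral conditions, so there is no base-induced chalcone opening and no loss of configuration at C2.

Step 3
Reactants: 5 (2S)-7-(TBSO)-2-[4-(TBSO)phenyl]-5-(3-methylbut-2-enyloxy)chroman-4-one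
Product: 6 (2S)-7-(TBSO)-2-[4-(TBSO)phenyl]-8-iodo-5-(3-methylbut-2-enyloxy)chroman-4-one
Conditions: NIS (1.05 equiv), MeCN, 0 °C → rt, dark
Reagents that add atoms: N-iodosuccinimide, O=C1CCC(=O)N1I
Why: Electrophilic aromatic iodination (SEAr) which, with O5 alkylated, is expected at C8, the less hindered position between O7 and the tied-back ring oxygen, because C6 is screened by the O5-prenyl and O7-silyl groups, while acid-free NIS should leave the ether alkene (no internal nucleophile) alone.

Step 4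
Reactants: 6 (2S)-7-(TBSO)-2-[4-(TBSO)phenyl]-8-iodo-5-(3-methylbut-2-enyloxy)chroman-4-one
Product: 7 (2S)-7-(TBSO)-2-[4-(TBSO)phenyl]-5-hydroxy-8-iodo-6-(3-methylbut-2-enyl)chroman-4-one
Conditions: montmorillonite K10 clay (Al2Si4O10(OH)2·nH2O, dried), CH2Cl2, 0 °C → rt
Reagents that add atoms: none
Why: Clay-promoted formal [1,3] O-to-C prenyl shift (ion-pair rearrangement of aryl prenyl ethers) in which the prenyl cation/acylphenol pair recombines through its unhindered CH2 end at C6, the only unsubstituted nucleophilic carbon of ring A now that iodine blocks C8, giving the linear prenyl group and restoring the chelated 5-OH.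

Step 5
Reactants: 3 methyl (2S)-oxirane-2-carboxylate
Product: 9 2-[(2S)-oxiran-2-yl]propan-2-ol, via epoxy ketone 8 (not isolated)
Conditions: MeMgCl (2.2 equiv), THF, −78 → −20 °C; aq NH4Cl; distil
Reagents that add atoms: methylmagnesium chloride, C[Mg]Cl
Why: Double Grignard addition to the ester through the methyl ketone at low temperature, where the chloride-based reagent does not open the oxirane and the oxiranyl C–H does not enolise, so the purchased (S) centre is carried unchanged.

Step 6
Reactants: 7 (2S)-7-(TBSO)-2-[4-(TBSO)phenyl]-5-hydroxy-8-iodo-6-(3-methylbut-2-enyl)chroman-4-one; 9 2-[(2S)-oxiran-2-yl]propan-2-ol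
Product: 11 (2S)-7-(TBSO)-2-[4-(TBSO)phenyl]-8-[(2S)-2,3-dihydroxy-3-methylbutyl]-5-hydroxy-6-(3-methylbut-2-enyl)chroman-4-one, via iodohydrin 10 (not isolated)
Conditions: 9 (2.5 equiv), NiBr2·MeOCH2CH2OMe (10 mol %), 4,4'-di-tert-butyl-2,2'-bipyridine (12 mol %), 4CzIPN (2 mol %), Et3N·HI (30 mol %), Et3N (3 equiv), degassed DMA, 450 nm LEDs, 25 °C
Reagents that add atoms: none
Why: Proposed new method: a nickel/photoredox cross-electrophile coupling on a substrate pair for which it has not been shown, namely a 2,6-dioxygenated aryl iodide carrying a free chelated phenol, an enolisable β-aryloxy ketone and a prenyl group, and an epoxide with an unprotected tertiary carbinol; Et3N·HI opens 9 at its CH2 terminus to iodohydrin 10, zerovalent nickel inserts into the C8–I bond of 7, the dye reduced by Et3N under blue light turns nickel over, the primary radical formed from 10 by iodine-atom abstraction is captured by the divalent aryl-nickel, and reductive elimination from trivalent nickel closes the C8–CH2 bond; the closest known reaction is the nickel/photoredox coupling of simple aryl iodides with terminal aliphatic epoxides through iodohydrins, and the side-chain stereocentre stays (S) because only the CH2–O bond of 9 is ever broken.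

Step 7
Reactants: 11 (2S)-7-(TBSO)-2-[4-(TBSO)phenyl]-8-[(2S)-2,3-dihydroxy-3-methylbutyl]-5-hydroxy-6-(3-methylbut-2-enyl)chroman-4-one
Product: 12 (2S)-8-[(2S)-2,3-dihydroxy-3-methylbutyl]-5,7-dihydroxy-2-(4-hydroxyphenyl)-6-(3-methylbut-2-enyl)chroman-4-one
Conditions: HF·pyridine, pyridine, THF, 0 °C → rt
Reagents that add atoms: none
Why: Fluoride cleavage of the two aryl silyl ethers under mildly acidic, non-basic conditions that leave the prenyl alkene, the diol and the base-sensitive C2 centre untouched.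

**Compound list**

1 | (2S)-naringenin, (2S)-5,7-dihydroxy-2-(4-hydroxyphenyl)chroman-4-one | O=C1C[C@@H](c2ccc(O)cc2)Oc2cc(O)cc(O)c12 | starting material
2 | prenol, 3-methylbut-2-en-1-ol | CC(C)=CCO | starting material
3 | methyl (2S)-oxirane-2-carboxylate, methyl (S)-glycidate | COC(=O)[C@@H]1CO1 | starting material
4 | (2S)-7-(TBSO)-2-[4-(TBSO)phenyl]-5-hydroxychroman-4-one | CC(C)(C)[Si](C)(C)Oc1cc(O)c2C(=O)C[C@@H](c3ccc(O[Si](C)(C)C(C)(C)C)cc3)Oc2c1 | intermediate
5 | (2S)-7-(TBSO)-2-[4-(TBSO)phenyl]-5-(3-methylbut-2-enyloxy)chroman-4-one | CC(C)(C)[Si](C)(C)Oc1cc(OCC=C(C)C)c2C(=O)C[C@@H](c3ccc(O[Si](C)(C)C(C)(C)C)cc3)Oc2c1 | intermediate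
6 | (2S)-7-(TBSO)-2-[4-(TBSO)phenyl]-8-iodo-5-(3-methylbut-2-enyloxy)chroman-4-one | CC(C)(C)[Si](C)(C)Oc1cc(OCC=C(C)C)c2C(=O)C[C@@H](c3ccc(O[Si](C)(C)C(C)(C)C)cc3)Oc2c1I | intermediate
7 | (2S)-7-(TBSO)-2-[4-(TBSO)phenyl]-5-hydroxy-8-iodo-6-(3-methylbut-2-enyl)chroman-4-one | CC(C)(C)[Si](C)(C)Oc1c(CC=C(C)C)c(O)c2C(=O)C[C@@H](c3ccc(O[Si](C)(C)C(C)(C)C)cc3)Oc2c1I | intermediate
8 | 1-[(2S)-oxiran-2-yl]ethan-1-one (epoxy ketone, not isolated) | CC(=O)[C@@H]1CO1 | intermediate
9 | 2-[(2S)-oxiran-2-yl]propan-2-ol | CC(C)(O)[C@@H]1CO1 | intermediate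
10 | (3R)-4-iodo-2-methylbutane-2,3-diol (iodohydrin, not isolated) | IC[C@H](O)C(C)(C)O | intermediate
11 | (2S)-7-(TBSO)-2-[4-(TBSO)phenyl]-8-[(2S)-2,3-dihydroxy-3-methylbutyl]-5-hydroxy-6-(3-methylbut-2-enyl)chroman-4-one | CC(C)(C)[Si](C)(C)Oc1c(CC=C(C)C)c(O)c2C(=O)C[C@@H](c3ccc(O[Si](C)(C)C(C)(C)C)cc3)Oc2c1C[C@H](O)C(C)(C)O | intermediate
12 | (2S)-8-[(2S)-2,3-dihydroxy-3-methylbutyl]-5,7-dihydroxy-2-(4-hydroxyphenyl)-6-(3-methylbut-2-enyl)chroman-4-one | CC(C)=CCc1c(O)c(C[C@H](O)C(C)(C)O)c2c(c1O)C(=O)C[C@@H](c1ccc(O)cc1)O2 | target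

**Step count**

Total steps: 7 (six in the main line, one for the epoxide arm).
Longest linear sequence: 6 (1 → 4 → 5 → 6 → 7 → 11 → 12).

**Three steps most likely to fail**

Step 6 (the proposed coupling). The iodide is electron-rich and flanked by a silyloxy group and the ring oxygen, so radical capture at nickel may be slow and hydrodeiodination of 7 or loss of the β-hydroxyl from the alkyl fragment may win. The fallback is known chemistry, sets out from 9 (with 7) and returns at 12. Epoxy alcohol 9 is opened at its CH2 terminus with LiI/AcOH in THF to give isolated (3R)-4-iodo-2-methylbutane-2,3-diol 10. 2,2-Dimethoxypropane/PPTS converts 10 into (4R)-4-(iodomethyl)-2,2,5,5-tetramethyl-1,3-dioxolane F1. F1 and 7 are joined in the dark by the established zinc-driven, nickel-catalysed reductive cross-electrophile coupling of an aryl iodide with a primary alkyl iodide (NiI2, 4,4'-di-tert-butyl-2,2'-bipyridine, pyridine, Zn dust, DMPU, 60 °C). This gives (2S)-7-(TBSO)-2-[4-(TBSO)phenyl]-5-hydroxy-6-(3-methylbut-2-enyl)-8-{[(4S)-2,2,5,5-tetramethyl-1,3-dioxolan-4-yl]methyl}chroman-4-one F2. HF·pyridine followed by 80% aqueous AcOH at 40 °C removes both silyl ethers and the acetonide to give 12. The light-driven in-situ iodohydrin manifold is thus replaced by a pre-formed, protected electrophile and a metal reductant.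

Step 4 (clay [1,3] shift). Yields of such shifts are moderate; loss of the prenyl group, acid-induced loss or migration of iodine, and partial acid-catalysed opening of ring C (erosion at C2, to be checked by chiral HPLC) are the dangers. The fallback sets out from 4 and returns at 7, replacing the ionic shift by a concerted [3,3] shift plus metathesis. Mitsunobu reaction of 4 with allyl alcohol (PPh3, DIAD, THF) gives (2S)-5-(allyloxy)-7-(TBSO)-2-[4-(TBSO)phenyl]chroman-4-one F3. NIS in MeCN gives (2S)-5-(allyloxy)-7-(TBSO)-2-[4-(TBSO)phenyl]-8-iodochroman-4-one F4. Aromatic Claisen rearrangement catalysed by Eu(fod)3 (europium tris(6,6,7,7,8,8,8-heptafluoro-2,2-dimethyloctane-3,5-dionate), CHCl3, 60 °C) delivers the allyl group to C6, the only open ortho position of O5. This gives (2S)-6-allyl-7-(TBSO)-2-[4-(TBSO)phenyl]-5-hydroxy-8-iodochroman-4-one F5. Olefin cross-metathesis with 2-methylbut-2-ene (second-generation Grubbs catalyst RuCl2(=CHPh)(PCy3)(H2IMes), CH2Cl2, 40 °C) turns allyl into prenyl and gives 7.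

Step 3 (C8 iodination). The C8/C6 preference rests on sterics and on analogy with 5,7-dialkoxyflavonoids, and NIS could attack the trisubstituted ether alkene. The fallback sets out from 4 and returns at 7, and makes the regiochemistry independent of the O5 substituent. Ortho-iodination of 4 directed by the free 5-OH (benzyltrimethylammonium dichloroiodate, CaCO3, CH2Cl2/MeOH, rt) gives (2S)-7-(TBSO)-2-[4-(TBSO)phenyl]-5-hydroxy-6-iodochroman-4-one F6. Stille coupling with tributyl(3-methylbut-2-enyl)stannane (Pd(PPh3)4, DMF, 80 °C) gives (2S)-7-(TBSO)-2-[4-(TBSO)phenyl]-5-hydroxy-6-(3-methylbut-2-enyl)chroman-4-one F7. NIS in MeCN at −20 °C then iodinates C8, the one ring A position left, to give 7. This last iodination runs next to a prenyl group, but the chelated 5-OH is a poor partner for iodo-etherification.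

Further compounds
F1 | step 6 | (4R)-4-(iodomethyl)-2,2,5,5-tetramethyl-1,3-dioxolane | IC[C@@H]1OC(C)(C)OC1(C)C
F2 | step 6 | (2S)-7-(TBSO)-2-[4-(TBSO)phenyl]-5-hydroxy-6-(3-methylbut-2-enyl)-8-{[(4S)-2,2,5,5-tetramethyl-1,3-dioxolan-4-yl]methyl}chroman-4-one | CC(C)(C)[Si](C)(C)Oc1c(CC=C(C)C)c(O)c2C(=O)C[C@@H](c3ccc(O[Si](C)(C)C(C)(C)C)cc3)Oc2c1C[C@@H]1OC(C)(C)OC1(C)C
F3 | step 4 | (2S)-5-(allyloxy)-7-(TBSO)-2-[4-(TBSO)phenyl]chroman-4-one | CC(C)(C)[Si](C)(C)Oc1cc(OCC=C)c2C(=O)C[C@@H](c3ccc(O[Si](C)(C)C(C)(C)C)cc3)Oc2c1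
F4 | step 4 | (2S)-5-(allyloxy)-7-(TBSO)-2-[4-(TBSO)phenyl]-8-iodochroman-4-one | CC(C)(C)[Si](C)(C)Oc1cc(OCC=C)c2C(=O)C[C@@H](c3ccc(O[Si](C)(C)C(C)(C)C)cc3)Oc2c1I
F5 | step 4 | (2S)-6-allyl-7-(TBSO)-2-[4-(TBSO)phenyl]-5-hydroxy-8-iodochroman-4-one | CC(C)(C)[Si](C)(C)Oc1c(CC=C)c(O)c2C(=O)C[C@@H](c3ccc(O[Si](C)(C)C(C)(C)C)cc3)Oc2c1I
F6 | step 3 | (2S)-7-(TBSO)-2-[4-(TBSO)phenyl]-5-hydroxy-6-iodochroman-4-one | CC(C)(C)[Si](C)(C)Oc1c(I)c(O)c2C(=O)C[C@@H](c3ccc(O[Si](C)(C)C(C)(C)C)cc3)Oc2c1
F7 | step 3 | (2S)-7-(TBSO)-2-[4-(TBSO)phenyl]-5-hydroxy-6-(3-methylbut-2-enyl)chroman-4-one | CC(C)(C)[Si](C)(C)Oc1c(CC=C(C)C)c(O)c2C(=O)C[C@@H](c3ccc(O[Si](C)(C)C(C)(C)C)cc3)Oc2c1
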